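Larch holds twice the substrate of alder at the same partner charge, so this pair compares two substrate charges at one partner charge.

| flask | substrate | partner | time |
|---|---|---|---|
| larch | 0.400 M | 0.440 M |  |
| alder | 0.200 M | 0.440 M |  |
| cedar | 0.160 M | 0.200 M | 7.2 h |

| larch run: time / h | larch run: [target] / M | alder run: time / h | alder run: [target] / M |
|---|---|---|---|
| 0.55 | 0.045 | 0.55 | 0.021 |
| 1.7 | 0.122 | 1.7 | 0.054 |
| 3.2 | 0.184 | 3.2 | 0.080 |
| 5.0 | 0.204 | 5.0 | 0.089 |
| 7.2 | 0.223 | 7.2 | 0.098 |

(readings scatter by 0.003 M)

- the power of [substrate] that the first rate follows, about the charge of the larch run; measure it at two percent of substrate made into target (one fixed amount of target, the same in the runs compared)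
- target in the cedar run at 7.2 h, as a share of the substrate charged

- Overall: substrate + partner -> target.
- Constant volume, constant temperature.
- An order is taken over about fifteen percent of the charge, up and down.

My zero of the scale is a first-order flask, in which each run turns the same share of its substrate per hour, whatever the charge. The departure from that zero is the power of substrate, and I read it from the first readings, though the alder reading is small against the scatter:

order = ln(target in larch / target in alder) / ln(charge ratio) = 1.10

So I take the runs as close to first order in substrate. That lets me carry one quantity, the specific rate κ, which is target made per hour per unit of substrate charged, read early in a run: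

κ(larch) = 0.045 M / (0.55 h × 0.400 M) = 0.205 h⁻¹

If κ held, larch would reach 77.1 % at 7.2 h, but it reads 55.8 %. The larch run therefore keeps a fraction f of the plain share:

f = 0.723

Substrate is the limiting reagent in cedar, with 0.160 M against 0.200 M of partner. The weak link is the power of partner, m, which no two runs vary. The overall equation does not give a kinetic power, so I take m as one, a trial value and not a reading:

κ(cedar) = κ(larch) × 0.200 M / 0.440 M = 0.0930 h⁻¹

cedar share = f × (plain share at that κ) = 35.3 %

The forecast, reckoned separately, gives 1.12 for the power of substrate and 38 % for cedar, above my figure. It leans on a different ground: “Larch loses half its partner yet shows no extra slowing”.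

    substrate + 2 partner → target + partner (0.9756 M⁻² h⁻¹)
    target + partner → side product (0.4212 M⁻¹ h⁻¹)
    substrate + partner + target → 2 target (5.292 M⁻² h⁻¹)

The cedar flask gives 22.4 %, and the power of substrate is 1.0. A fit of the main steps alone puts cedar at 25.1 %. Keeping f, the cedar result asks for a κ of 0.0514 h⁻¹, which is 0.251 of κ in larch, while the partner charge stands at 0.455 of larch. The reforged power of partner in cedar is therefore m = 1.75.

(All runs were generated by integration from invented constants, noise included.)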